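Slowness opened the meeting: the first speaker noted that elm read 0% of J at 0.500 min and 4.5% at 1.33 min, so something slow seems to stand between Z and J, while larch, with twice the X, read more at 0.833 min, 6.5% against elm's 1.2%.

| flask | Z | X | remark | time |
|---|---|---|---|---|
| elm | 28 mM | 1.1 equiv | run made earlier |  |
| ash | 14 mM | 1.1 equiv | run made earlier |  |
| oak | 56 mM | 1.1 equiv | run made earlier |  |
| larch | 28 mM | 2.2 equiv | run made earlier |  |
| Friday's | 28 mM | 1.10 equiv (fed, over 30 s) | all else is in the flask from the start; the feed brings no volume worth counting | 6.0 min |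
| Monday's | 28 mM | 1.10 equiv (fed, over 5.0 min) | all else is in the flask from the start; the feed brings no volume worth counting | 6.0 min |
| Wednesday's | 28 mM | 1.10 equiv | everything together at the start | 6.0 min |
| Thursday's | 28 mM (fed, over 5.0 min) | 1.10 equiv | all else is in the flask from the start; the feed brings no volume worth counting | 6.0 min |
| Tuesday's | 28 mM (in portions, 4, over 5.0 min) | 1.10 equiv | first portion at the start, last at 5.0 min | 6.0 min |

- elm (time / min: J / %, Q / %): 0.500: 0, 2.6; 0.833: 1.2, 2.0; 1.33: 4.5, 0; 2.00: 10.0, 2.8; 4.00: 22.0, 8.5; 6.00: 28.5, 9.6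
- ash (time / min: J / %, Q / %): 0.667: 0, 1.5; 1.33: 2.8, 0.4; 2.00: 6.2, 1.4; 2.50: 7.4, 1.8; 3.00: 10.0, 3.0; 4.00: 13.8, 5.5
- oak (time / min: J / %, Q / %): 0.250: 1.9, 0; 0.667: 4.3, 0.1; 1.33: 9.5, 0; 2.00: 17.6, 2.3; 3.00: 23.3, 6.0; 4.00: 30.2, 5.6
- larch (time / min: J / %, Q / %): 0.333: 2.5, 0; 0.833: 6.5, 0; 1.50: 12.8, 0.5; 2.50: 25.7, 2.8; 4.00: 36.3, 1.6

(standard deviation of a reading: 1 percentage point)

- percent here means Z units held: one Q counts as two
- a reading or a percentage of J counts all its forms, free or not

- the flask that comes out highest in share of J in J plus Q, or "all alike" when all lie within 1.5 percentage points (Friday's / Monday's / Wednesday's / Thursday's / Tuesday's / all alike)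
- share of J in J plus Q at the end, Friday's
- share of J in J plus Q at the end, Monday's
- share of J in J plus Q at the end, Wednesday's
- share of J in J plus Q at the end, Thursday's
- share of J in J plus Q at the end, Tuesday's

The first speaker argued that Q, which also comes late, is the waste of that slow stage, and proposed following one number: Q over J at a reading, 0.337 at the end of elm, called the waste ratio, the inverse of the usual selectivity factor. The asked share of J is then one over one plus this ratio.

The second speaker pooled the last two readings of each run. Elm gave 0.358 and larch 0.0710, a fall by 5.05 for doubled X at the same Z. Ash gave 0.357 and oak, with 56 mM of Z against ash's 14 mM at the same equivalents, 0.217, a fall by 1.65. Raising both charges together thus cut the ratio less than doubling X at the same Z, so the meeting took the waste ratio to fall as X rises and to rise as Z rises at a given X, and set no firm power on Z.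

Wednesday's repeats elm, and Friday's feed of 30 s is far shorter than the 6.0 min of the run, so both went down at 74.8%. My own entry: Z fed over 5.0 min stands on average at about half of elm's fraction, which I judged rather than measured, and I took the ratio in proportion to Z, also a judgement, giving a waste ratio of 0.168, half of elm's, and a share of 85.6% for Tuesday's and Thursday's, which this reckoning cannot part.

The forecast gave 74% for Friday's, 55% for Monday's, 75% for Wednesday's, 88% for Thursday's and 86% for Tuesday's, with Thursday's highest, holding that “Feeding Z slowly into full X halves average Z”.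

The flasks give 71.4% for Friday's, 57.8% for Monday's, 71.6% for Wednesday's, 82.2% for Thursday's and 83.9% for Tuesday's, so Tuesday's is highest, with a waste ratio of 0.192.

    Z → G (k = 0.00457 s⁻¹)
    X + G → J (k = 0.281 M⁻¹ s⁻¹)
    2 G → Q (k = 0.0994 M⁻¹ s⁻¹)
    X + J ⇌ E, settled at all times (K = 99.0 M⁻¹)
    J ⇌ L (K = 1.71, k = 0.0581 s⁻¹)

In Tuesday's at 3.64 min, X uses G 8.8 times as fast as G uses itself, a ratio of 0.114 at that moment. At 6.00 min, Tuesday's holds 9.91% of L beside 19.5% of J, and Q over the two together is 0.127. For the neighbour of Tuesday's with 4.40 equiv of X, two doublings of Tuesday's 1.10 equiv, the fall read from elm and larch, taken twice, divides 0.192 down to 0.00754, a share of 99.3%, and that flask gives 99.0%.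

The data come from a simulation for substances that don't exist, and the scatter is random.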